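The route rests on disconnecting C1–C5 and C1–C10 of the hydroazulene. Ring B without C1 (C5–C10) is read as a benzene ring: C5 is the ipso carbon, the oxygenated C6 and C10 are its two ortho carbons and the methyl-bearing C8 is para. In the key step a chiral copper carbenoid, generated at the future C1 of an α-methyl diazoketone, adds across the ipso–ortho bond and the resulting norcaradiene undergoes electrocyclic ring opening. This one operation closes ring A, expands the arene into ring B and sets the quaternary stereocentre C1, with both ring B oxygens and the C8 methyl already in place. The precursor is the symmetric aryl diazoketone 11.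

Key step: step 5

Remark: from 14 on the core carries daucane numbering (ring A C1–C5, ring B C1 and C5–C10, isopropyl C11–C13); β is the face of the C1 methyl group and α the opposite face; all bicyclic compounds are trans-fused (1β-methyl, 5α-H); hydride is assumed to add to the C10 carbonyl anti to the C1 methyl group.

Step 1
Reactants: 1 3,5-dimethoxytoluene
Product: 3 2,6-dimethoxy-4-methylbenzaldehyde, via (2,6-dimethoxy-4-methylphenyl)lithium 2 (not isolated)
Conditions: n-BuLi (1.1 equiv), TMEDA, Et2O, 0 °C → rt; DMF, 0 °C; then H2O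
Reagents that add atoms: N,N-dimethylformamide CN(C)C=O
Why: Directed ortho-metalation removes the proton flanked by both methoxy groups, the most acidic and best-coordinated ring position, and formylation of aryllithium 2 with DMF gives the aldehyde after collapse of the hemiaminal.

Step 2
Reactants: 3 2,6-dimethoxy-4-methylbenzaldehyde; 4 malonic acid
Product: 6 (E)-3-(2,6-dimethoxy-4-methylphenyl)prop-2-enoic acid, via arylidenemalonic acid 5 (not isolated)
Conditions: pyridine, piperidine (cat.), 90 °C
Reagents that add atoms: malonic acid (4) OC(=O)CC(=O)O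
Why: Knoevenagel–Doebner condensation gives the arylidenemalonic acid 5, which decarboxylates in hot pyridine to the (E)-cinnamic acid.

Step 3
Reactants: 6 (E)-3-(2,6-dimethoxy-4-methylphenyl)prop-2-enoic acid
Product: 7 3-(2,6-dimethoxy-4-methylphenyl)propanoic acid
Conditions: H2 (1 atm), Pd/C (10%), EtOAc, rt
Reagents that add atoms: none
Why: Heterogeneous hydrogenation saturates the conjugated C=C bond and leaves the arene, the ethers and the acid untouched.

Step 4
Reactants: 7 3-(2,6-dimethoxy-4-methylphenyl)propanoic acid; 8 N-ethyl-N-nitrosourea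
Product: 11 2-diazo-5-(2,6-dimethoxy-4-methylphenyl)pentan-3-one, via acid chloride 9 (not isolated), via diazoethane 10 (not isolated)
Conditions: (COCl)2, DMF (cat.), CH2Cl2, 0 °C → rt, evaporate; then CH3CHN2 (3 equiv, from 8, aq. KOH, Et2O, −10 °C), Et2O, −20 → 0 °C
Reagents that add atoms: N-ethyl-N-nitrosourea (8) CCN(N=O)C(N)=O
Why: Acylation of a diazoalkane by an acid chloride (the first stage of an Arndt–Eistert sequence) gives the α-methyl diazoketone, and the excess diazoethane consumes the HCl so that no α-chloroketone forms.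

Step 5
Reactants: 11 2-diazo-5-(2,6-dimethoxy-4-methylphenyl)pentan-3-one
Product: 13 (8aS)-4,8-dimethoxy-6,8a-dimethyl-3,8a-dihydroazulen-1(2H)-one, via norcaradiene 12 (not isolated)
Conditions: Cu(MeCN)4PF6 (5 mol%), (4S,4′S)-2,2′-(propane-2,2-diyl)bis(4-phenyl-4,5-dihydrooxazole) (6 mol%), NaB[3,5-(CF3)2C6H3]4 (6 mol%), CH2Cl2, 40 °C, slow addition of 11
Reagents that add atoms: none
Why: The monovalent copper bis(oxazoline) complex converts 11 into an electrophilic α-keto carbenoid at the future C1, which adds to the ipso–ortho π bond C5–C10 of the tethered arene in a [2+1] cycloaddition to give norcaradiene 12; thermally allowed disrotatory 6π electrocyclic opening of the C5–C10 σ bond then gives cycloheptatriene 13. The closest known reaction type is the enantioselective intramolecular Buchner reaction of α-alkyl α-diazoketones to 8a-alkyl azulenones with copper bis(oxazoline) catalysts. Ring A is closed by the C1–C5 bond (5-exo attack of the tethered carbenoid on the ipso carbon, the cyclopropane being completed at C10), whereas ring B is not cyclised from a chain but arises by expansion of the benzene ring (C1–C10 formed, C5–C10 broken). The only new stereocentre, C1, is controlled by the ligand, which must choose one of the two enantiotopic ipso–ortho bonds of the symmetric aryl group; the sense of induction is not predicted here and the antipodal ligand is to be used should it prove opposite. The step needs chemoselectivity for arene addition over 1,2-hydride migration from the C1 methyl, aromatic C–H insertion and attack by the methoxy oxygens: both ortho positions are substituted, the arene is electron-rich and symmetric (one regioisomer), and slow addition to a cationic copper catalyst should disfavour the hydride shift.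

Step 6
Reactants: 13 (8aS)-4,8-dimethoxy-6,8a-dimethyl-3,8a-dihydroazulen-1(2H)-one
Product: 14 11,12,13-trinordauc-8-ene-2,6,10-trione (5αH)
Conditions: 2 M aq. HCl, THF, 0 °C → rt
Reagents that add atoms: water O
Why: Acid-catalysed enol ether hydrolysis: protonation at the triene terminus C5 gives a bis(methoxy)pentadienyl cation that water converts into the two ketones, and the proton should add to C5 anti to the adjacent C1 methyl group (α face), which sets the trans ring fusion; the trione may equilibrate with its ring B dienol, which the next step also silylates at O6.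

Step 7
Reactants: 14 11,12,13-trinordauc-8-ene-2,6,10-trione (5αH)
Product: 15 2,6-bis(triisopropylsilyloxy)-11,12,13-trinordauca-2,6,8-trien-10-one (5αH)
Conditions: i-Pr3SiOTf (2.1 equiv), Et3N (3 equiv), CH2Cl2, −78 → 0 °C
Reagents that add atoms: triisopropylsilyl trifluoromethanesulfonate CC(C)[Si](C(C)C)(C(C)C)OS(=O)(=O)C(F)(F)F
Why: Soft enolisation and O-silylation with a silyl triflate: the C2 ketone can only enolise towards C3, and the ring B vinylogous acid (C7–H is doubly activated) should be silylated at O6, the oxygen not flanked by the quaternary C1, which leaves C10 as the only free carbonyl and C6 as a fluoride-labile dienol ether.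

Step 8
Reactants: 15 2,6-bis(triisopropylsilyloxy)-11,12,13-trinordauca-2,6,8-trien-10-one (5αH)
Product: 17 10β-hydroxy-11,12,13-trinordauc-8-ene-2,6-dione (5αH), via C10 carbinol 16 (not isolated)
Conditions: i-Bu2AlH (1.3 equiv), CH2Cl2, −78 °C; then Bu4NF (2.5 equiv), THF, −78 → 0 °C; AcOH, H2O; aq. potassium sodium tartrate
Reagents that add atoms: none
Why: 1,2-Reduction of the vinylogous ester carbonyl by i-Bu2AlH while C2 is masked as its silyl enol ether, with hydride expected to add to C10 anti to the axial C1 methyl group (10β-OH); fluoride then frees the C2 enolate and the C6 dienolate, whose kinetic protonation at the α-carbon C7 gives the β,γ-unsaturated ketone and so fixes the alkene at C8=C9 without any acid that could ionise the doubly allylic C10–O bond.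

Step 9
Reactants: 17 10β-hydroxy-11,12,13-trinordauc-8-ene-2,6-dione (5αH)
Product: 18 10β-(tert-butyldimethylsilyloxy)-11,12,13-trinordauc-8-ene-2,6-dione (5αH)
Conditions: t-BuMe2SiOTf (1.2 equiv), 2,6-lutidine (2 equiv), CH2Cl2, −78 °C
Reagents that add atoms: tert-butyldimethylsilyl trifluoromethanesulfonate CC(C)(C)[Si](C)(C)OS(=O)(=O)C(F)(F)F
Why: Silylation of a hindered secondary alcohol with a silyl triflate and a non-nucleophilic base, which blocks retro-aldol cleavage between C10–OH and the C2 ketone and protects C10 against the later oxidant and organometallic reagent.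

Step 10
Reactants: 18 10β-(tert-butyldimethylsilyloxy)-11,12,13-trinordauc-8-ene-2,6-dione (5αH)
Product: 19 10β-(tert-butyldimethylsilyloxy)-6,6-(ethylenedioxy)-11,12,13-trinordauc-8-en-2-one (5αH)
Conditions: Me3SiOCH2CH2OSiMe3 (1.5 equiv), Me3SiOTf (5 mol%), CH2Cl2, −78 °C; pyridine
Reagents that add atoms: 1,2-bis(trimethylsilyloxy)ethane C[Si](C)(C)OCCO[Si](C)(C)C
Why: Kinetically controlled silyl-transfer ketalisation should take the more accessible C6 ketone in preference to the C2 ketone that is flanked by the quaternary C1, the β,γ-alkene does not move at −78 °C, and the sp3 ketal removes the acidity of C5–H for the base-mediated steps that follow.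

Step 11
Reactants: 19 10β-(tert-butyldimethylsilyloxy)-6,6-(ethylenedioxy)-11,12,13-trinordauc-8-en-2-one (5αH)
Product: 21 10β-(tert-butyldimethylsilyloxy)-6,6-(ethylenedioxy)-11,12,13-trinordauca-3,8-dien-2-one (5αH), via trimethylsilyl enol ether 20 (not isolated)
Conditions: LiN(i-Pr)2 (1.2 equiv), THF, −78 °C; Me3SiCl; then Pd(OAc)2 (1.1 equiv), MeCN, rt
Reagents that add atoms: none
Why: Saegusa–Ito dehydrogenation: C3 is the only enolisable position of the C2 ketone, so silyl enol ether 20 forms regiospecifically and divalent palladium converts it into the C3=C4 enone by β-hydride elimination.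

Step 12
Reactants: 21 10β-(tert-butyldimethylsilyloxy)-6,6-(ethylenedioxy)-11,12,13-trinordauca-3,8-dien-2-one (5αH)
Product: 22 10β-(tert-butyldimethylsilyloxy)-3α,4α-epoxy-6,6-(ethylenedioxy)-11,12,13-trinordauc-8-en-2-one (5αH)
Conditions: 30% aq. H2O2, NaOH (0.2 equiv), MeOH, 0 °C
Reagents that add atoms: hydrogen peroxide OO
Why: Weitz–Scheffer nucleophilic epoxidation attacks only the electron-poor C3=C4 bond (C8=C9 is not conjugated to a carbonyl); hydroperoxide should add to C4 from the α face, anti to the C5–C6 bond and the C1 methyl, but both new stereocentres are erased later.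

Step 13
Reactants: 22 10β-(tert-butyldimethylsilyloxy)-3α,4α-epoxy-6,6-(ethylenedioxy)-11,12,13-trinordauc-8-en-2-one (5αH)
Product: 24 10β-(tert-butyldimethylsilyloxy)-6,6-(ethylenedioxy)-11,12,13-trinordauca-2,8-dien-4α-ol (5αH), via epoxy hydrazone 23 (not isolated)
Conditions: N2H4·H2O (3 equiv), AcOH (0.3 equiv), MeOH, 0 °C → rt
Reagents that add atoms: none
Why: Wharton transposition: hydrazone 23 opens the epoxide to an alkenyl diazene that loses N2, which moves the oxygen function from C2 to C4 (the C4–O bond of the epoxide is kept, hence 4α-OH) and leaves a C2=C3 alkene.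

Step 14
Reactants: 24 10β-(tert-butyldimethylsilyloxy)-6,6-(ethylenedioxy)-11,12,13-trinordauca-2,8-dien-4α-ol (5αH)
Product: 25 10β-(tert-butyldimethylsilyloxy)-6,6-(ethylenedioxy)-11,12,13-trinordauc-8-en-4α-ol (5αH)
Conditions: 2-nitrobenzenesulfonohydrazide (3 equiv), Et3N, CH2Cl2, rt
Reagents that add atoms: none
Why: Diimide reduction: the concerted syn transfer of H2 is much faster for the cis-disubstituted C2=C3 bond than for the trisubstituted C8=C9 bond, and unlike catalytic hydrogenation it cannot cleave or isomerise the allylic C–O systems.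

Step 15
Reactants: 25 10β-(tert-butyldimethylsilyloxy)-6,6-(ethylenedioxy)-11,12,13-trinordauc-8-en-4α-ol (5αH)
Product: 26 10β-(tert-butyldimethylsilyloxy)-6,6-(ethylenedioxy)-11,12,13-trinordauc-8-en-4-one (5αH)
Conditions: Dess–Martin periodinane (1.3 equiv), CH2Cl2, 0 °C → rt
Reagents that add atoms: none
Why: Dess–Martin oxidation of the secondary C4 alcohol under non-basic conditions, which should not epimerise C5 or eliminate the β-ketal oxygen.

Step 16
Reactants: 26 10β-(tert-butyldimethylsilyloxy)-6,6-(ethylenedioxy)-11,12,13-trinordauc-8-en-4-one (5αH); 27 isopropylmagnesium chloride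
Product: 28 10β-(tert-butyldimethylsilyloxy)-6,6-(ethylenedioxy)dauc-8-en-4β-ol (5αH)
Conditions: CeCl3 (1.5 equiv), i-PrMgCl (1.5 equiv), THF, −78 → 0 °C; then H2O
Reagents that add atoms: isopropylmagnesium chloride (27) CC(C)[Mg]Cl
Why: Organocerium 1,2-addition (low basicity suppresses enolisation at C3 and C5 and β-hydride reduction); the nucleophile should attack the cyclopentanone from the α face, which carries only the C5 hydrogen, because the β face is screened by the 1,3-related axial C1 methyl group and the C6 ketal, giving 4α-isopropyl and 4β-OH.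

Step 17
Reactants: 28 10β-(tert-butyldimethylsilyloxy)-6,6-(ethylenedioxy)dauc-8-en-4β-ol (5αH)
Product: 29 10β-(tert-butyldimethylsilyloxy)-4β-hydroxydauc-8-en-6-one (5αH)
Conditions: pyridinium p-toluenesulfonate (0.2 equiv), acetone/H2O (10:1), 40 °C
Reagents that add atoms: water O
Why: Mild acid-catalysed ketal hydrolysis frees the C6 ketone; the silyl ether and the tertiary alcohol survive, and so weak an acid should neither dehydrate the β-hydroxy ketone, epimerise C5 nor move the C8=C9 bond into conjugation.

Step 18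
Reactants: 29 10β-(tert-butyldimethylsilyloxy)-4β-hydroxydauc-8-en-6-one (5αH)
Product: 30 10β-(tert-butyldimethylsilyloxy)dauc-8-ene-4β,6α-diol (5αH)
Conditions: Me4NBH(OAc)3 (5 equiv), MeCN/AcOH (1:1), −30 °C
Reagents that add atoms: none
Why: Evans–Saksena reduction: the alkoxy(diacetoxy)borohydride formed at the 4β-hydroxyl delivers hydride intramolecularly to the β face of the C6 ketone through a six-membered transition state, which gives the anti 1,3-diol with 6α-OH, the epimer that simple hydrides would not favour.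

Step 19
Reactants: 30 10β-(tert-butyldimethylsilyloxy)dauc-8-ene-4β,6α-diol (5αH); 31 4-methoxybenzoyl chloride
Product: 32 10β-(tert-butyldimethylsilyloxy)-6α-(4-methoxybenzoyloxy)dauc-8-en-4β-ol (5αH)
Conditions: 4-MeOC6H4COCl (1.5 equiv), Et3N, DMAP (cat.), CH2Cl2, 0 °C → rt
Reagents that add atoms: 4-methoxybenzoyl chloride (31) COc1ccc(cc1)C(=O)Cl
Why: DMAP-catalysed acylation of the secondary 6α-alcohol; the tertiary C4 alcohol is too hindered to react and C10 is still silylated.

Step 20
Reactants: 32 10β-(tert-butyldimethylsilyloxy)-6α-(4-methoxybenzoyloxy)dauc-8-en-4β-ol (5αH)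
Product: 33 6α-(4-methoxybenzoyloxy)dauc-8-ene-4β,10β-diol (5αH)
Conditions: Bu4NF (2 equiv), AcOH (2 equiv), THF, rt
Reagents that add atoms: none
Why: Fluoride cleavage of the silyl ether, buffered by acetic acid so that no alkoxide or hydroxide can attack or shift the ester.

Step 21
Reactants: 33 6α-(4-methoxybenzoyloxy)dauc-8-ene-4β,10β-diol (5αH); 34 angelic acid
Product: 35 10α-[(Z)-2-methylbut-2-enoyloxy]-6α-(4-methoxybenzoyloxy)dauc-8-en-4β-ol (5αH), the target CNP0168729.1
Conditions: PPh3 (2 equiv), diisopropyl azodicarboxylate (2 equiv), toluene, 0 °C → rt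
Reagents that add atoms: angelic acid (34) C/C=C(/C)C(=O)O
Why: Mitsunobu esterification: angelate attacks the C10 alkoxyphosphonium ion in an SN2 step from the open α face and inverts 10β-OH to the 10α-ester; the acid reacts as a carboxylate and is never activated at its acyl carbon, so the Z alkene should not isomerise to the tiglate, and the tertiary C4 alcohol is inert.

Compound list
1 | 3,5-dimethoxytoluene | COc1cc(C)cc(OC)c1 | starting material
2 | (2,6-dimethoxy-4-methylphenyl)lithium | [Li]c1c(OC)cc(C)cc1OC | intermediate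
3 | 2,6-dimethoxy-4-methylbenzaldehyde | COc1cc(C)cc(OC)c1C=O | intermediate
4 | malonic acid | OC(=O)CC(=O)O | starting material
5 | 2-[(2,6-dimethoxy-4-methylphenyl)methylidene]propanedioic acid | COc1cc(C)cc(OC)c1C=C(C(=O)O)C(=O)O | intermediate
6 | (E)-3-(2,6-dimethoxy-4-methylphenyl)prop-2-enoic acid | COc1cc(C)cc(OC)c1/C=C/C(=O)O | intermediate
7 | 3-(2,6-dimethoxy-4-methylphenyl)propanoic acid | COc1cc(C)cc(OC)c1CCC(=O)O | intermediate
8 | N-ethyl-N-nitrosourea | CCN(N=O)C(N)=O | starting material
9 | 3-(2,6-dimethoxy-4-methylphenyl)propanoyl chloride | COc1cc(C)cc(OC)c1CCC(=O)Cl | intermediate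
10 | diazoethane | CC=[N+]=[N-] | intermediate
11 | 2-diazo-5-(2,6-dimethoxy-4-methylphenyl)pentan-3-one | COc1cc(C)cc(OC)c1CCC(=O)C(C)=[N+]=[N-] | intermediate
12 | norcaradiene valence isomer of 13 (cyclopropane C1–C5–C10; diene C6=C7–C8=C9; C2 ketone) | COC1=CC(C)=C[C@]2(OC)[C@@]3(C)C(=O)CC[C@@]123 | intermediate
13 | (8aS)-4,8-dimethoxy-6,8a-dimethyl-3,8a-dihydroazulen-1(2H)-one | COC1=CC(C)=CC(OC)=C2CCC(=O)[C@]12C | intermediate
14 | 11,12,13-trinordauc-8-ene-2,6,10-trione (5αH) | O=C1C=C(C)CC(=O)[C@@H]2[C@]1(C)C(=O)CC2 | intermediate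
15 | 2,6-bis(triisopropylsilyloxy)-11,12,13-trinordauca-2,6,8-trien-10-one (5αH) | O=C1C=C(C)C=C(O[Si](C(C)C)(C(C)C)C(C)C)[C@@H]2[C@]1(C)C(O[Si](C(C)C)(C(C)C)C(C)C)=CC2 | intermediate
16 | 2,6-bis(triisopropylsilyloxy)-11,12,13-trinordauca-2,6,8-trien-10β-ol (5αH; formed as its aluminium alkoxide) | O[C@H]1C=C(C)C=C(O[Si](C(C)C)(C(C)C)C(C)C)[C@@H]2[C@]1(C)C(O[Si](C(C)C)(C(C)C)C(C)C)=CC2 | intermediate
17 | 10β-hydroxy-11,12,13-trinordauc-8-ene-2,6-dione (5αH) | O[C@H]1C=C(C)CC(=O)[C@@H]2[C@]1(C)C(=O)CC2 | intermediate
18 | 10β-(tert-butyldimethylsilyloxy)-11,12,13-trinordauc-8-ene-2,6-dione (5αH) | C[Si](C)(C(C)(C)C)O[C@H]1C=C(C)CC(=O)[C@@H]2[C@]1(C)C(=O)CC2 | intermediate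
19 | 10β-(tert-butyldimethylsilyloxy)-6,6-(ethylenedioxy)-11,12,13-trinordauc-8-en-2-one (5αH) | C[Si](C)(C(C)(C)C)O[C@H]1C=C(C)CC3(OCCO3)[C@@H]2[C@]1(C)C(=O)CC2 | intermediate
20 | 10β-(tert-butyldimethylsilyloxy)-6,6-(ethylenedioxy)-2-(trimethylsilyloxy)-11,12,13-trinordauca-2,8-diene (5αH) | C[Si](C)(C(C)(C)C)O[C@H]1C=C(C)CC3(OCCO3)[C@@H]2[C@]1(C)C(O[Si](C)(C)C)=CC2 | intermediate
21 | 10β-(tert-butyldimethylsilyloxy)-6,6-(ethylenedioxy)-11,12,13-trinordauca-3,8-dien-2-one (5αH) | C[Si](C)(C(C)(C)C)O[C@H]1C=C(C)CC3(OCCO3)[C@@H]2[C@]1(C)C(=O)C=C2 | intermediate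
22 | 10β-(tert-butyldimethylsilyloxy)-3α,4α-epoxy-6,6-(ethylenedioxy)-11,12,13-trinordauc-8-en-2-one (5αH) | C[Si](C)(C(C)(C)C)O[C@H]1C=C(C)CC3(OCCO3)[C@@H]2[C@]1(C)C(=O)[C@H]4O[C@@H]24 | intermediate
23 | C2 hydrazone of 22 | C[Si](C)(C(C)(C)C)O[C@H]1C=C(C)CC3(OCCO3)[C@@H]2[C@]1(C)C(=NN)[C@H]4O[C@@H]24 | intermediate
24 | 10β-(tert-butyldimethylsilyloxy)-6,6-(ethylenedioxy)-11,12,13-trinordauca-2,8-dien-4α-ol (5αH) | C[Si](C)(C(C)(C)C)O[C@H]1C=C(C)CC3(OCCO3)[C@@H]2[C@]1(C)C=C[C@H]2O | intermediate
25 | 10β-(tert-butyldimethylsilyloxy)-6,6-(ethylenedioxy)-11,12,13-trinordauc-8-en-4α-ol (5αH) | C[Si](C)(C(C)(C)C)O[C@H]1C=C(C)CC3(OCCO3)[C@@H]2[C@]1(C)CC[C@H]2O | intermediate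
26 | 10β-(tert-butyldimethylsilyloxy)-6,6-(ethylenedioxy)-11,12,13-trinordauc-8-en-4-one (5αH) | C[Si](C)(C(C)(C)C)O[C@H]1C=C(C)CC3(OCCO3)[C@@H]2[C@]1(C)CCC2=O | intermediate
27 | isopropylmagnesium chloride | CC(C)[Mg]Cl | starting material
28 | 10β-(tert-butyldimethylsilyloxy)-6,6-(ethylenedioxy)dauc-8-en-4β-ol (5αH; isopropyl 4α) | C[Si](C)(C(C)(C)C)O[C@H]1C=C(C)CC3(OCCO3)[C@@H]2[C@]1(C)CC[C@@]2(O)C(C)C | intermediate
29 | 10β-(tert-butyldimethylsilyloxy)-4β-hydroxydauc-8-en-6-one (5αH) | C[Si](C)(C(C)(C)C)O[C@H]1C=C(C)CC(=O)[C@@H]2[C@]1(C)CC[C@@]2(O)C(C)C | intermediate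
30 | 10β-(tert-butyldimethylsilyloxy)dauc-8-ene-4β,6α-diol (5αH) | C[Si](C)(C(C)(C)C)O[C@H]1C=C(C)C[C@H](O)[C@@H]2[C@]1(C)CC[C@@]2(O)C(C)C | intermediate
31 | 4-methoxybenzoyl chloride | COc1ccc(cc1)C(=O)Cl | starting material
32 | 10β-(tert-butyldimethylsilyloxy)-6α-(4-methoxybenzoyloxy)dauc-8-en-4β-ol (5αH) | C[Si](C)(C(C)(C)C)O[C@H]1C=C(C)C[C@H](OC(=O)c3ccc(OC)cc3)[C@@H]2[C@]1(C)CC[C@@]2(O)C(C)C | intermediate
33 | 6α-(4-methoxybenzoyloxy)dauc-8-ene-4β,10β-diol (5αH) | O[C@H]1C=C(C)C[C@H](OC(=O)c3ccc(OC)cc3)[C@@H]2[C@]1(C)CC[C@@]2(O)C(C)C | intermediate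
34 | angelic acid, (Z)-2-methylbut-2-enoic acid | C/C=C(/C)C(=O)O | starting material
35 | 10α-[(Z)-2-methylbut-2-enoyloxy]-6α-(4-methoxybenzoyloxy)dauc-8-en-4β-ol (5αH), CNP0168729.1 | C/C=C(/C)C(=O)O[C@@H]1C=C(C)C[C@H](OC(=O)c2ccc(OC)cc2)[C@@H]2[C@]1(C)CC[C@@]2(O)C(C)C | target

Total step count: 21. Longest linear sequence: 21 steps (1 to 35); compounds 4, 8, 27, 31 and 34 are bought.

Steps most likely to fail

Step 5. The carbenoid may be consumed by 1,2-hydride migration from its methyl group, or by attack of a methoxy oxygen, before it adds to the doubly ortho-substituted ipso–ortho bond. The fallback replaces the methyl group during the cyclisation by an ester, so that the carbenoid has no β-hydrogen, and turns the ester into the methyl group afterwards. It sets out from acid 7 and comes back at 13.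
- Activation of 7 with 1,1′-carbonyldiimidazole and reaction with the magnesium salt of monomethyl malonate would give the β-keto ester F1.
- Diazo transfer (4-acetamidobenzenesulfonyl azide, Et3N) would give the diazo keto ester F2.
- Buchner cyclisation of F2 with a chiral dirhodium tetracarboxylate such as dirhodium tetrakis[(S)-N-phthaloyl-tert-leucinate], Rh2(S-PTTL)4, would give the azulenone ester F3.
- LiAlH4 would reduce ketone and ester to the diol F4.
- Tosylation of the primary hydroxyl (TsCl, pyridine) would give the tosylate F5.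
- LiBHEt3 would displace the neopentyl tosylate by hydride to give the methyl carbinol F6.
- Dess–Martin oxidation of F6 would return ketone 13.

Step 7. Silylation of the ring B vinylogous acid may fail to discriminate O6 from O10, or may run on to a trienyl bis(silyl ether); the wrong carbonyl would then be reduced in step 8 and the alkene would end at C7=C8. The fallback sets the regiochemistry under thermodynamic instead of kinetic control. It sets out from trione 14 and comes back at 17.
- Acid-catalysed condensation of 14 with 2-(trimethylsilyl)ethanol (TsOH, benzene, removal of water) should equilibrate to the vinylogous ester F7, with the alkoxy group on the less hindered C6.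
- The C2 ketone would be masked in situ as its lithium enolate (LiN(i-Pr)2, −78 °C) while i-Bu2AlH reduces C10, giving the 10β-carbinol F8.
- Bu4NF would then fragment the 2-silylethyl dienol ether of F8 to the C6 dienolate, whose protonation at C7 returns hydroxy diketone 17.

Step 21. Displacement at the neopentyl, allylic C10 may be slow, so that the alkoxyphosphonium ion ionises instead; that would lead to allylic transposition towards C8, elimination to a diene or loss of stereochemical fidelity. The fallback inverts C10 by oxidation and reagent-controlled reduction and then acylates with retention. It sets out from alcohol 33 and comes back at target 35.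
- MnO2 would oxidise the allylic alcohol of 33 to the enone F9.
- Corey–Bakshi–Shibata reduction would give the 10α-alcohol F10; the oxazaborolidine enantiomer that delivers hydride to the β face is chosen in a test reaction (catecholborane, −78 °C).
- Yamaguchi esterification of F10 with angelic acid 34 (2,4,6-trichlorobenzoyl chloride, Et3N, then DMAP, toluene, 80 °C) would give 35 with retention at C10.
- The same acylation with retention would be used directly if step 8 should deliver the 10α-alcohol.

Further compounds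
F1 | step 5 | methyl 5-(2,6-dimethoxy-4-methylphenyl)-3-oxopentanoate | COC(=O)CC(=O)CCc1c(OC)cc(C)cc1OC
F2 | step 5 | methyl 2-diazo-5-(2,6-dimethoxy-4-methylphenyl)-3-oxopentanoate | COC(=O)C(=[N+]=[N-])C(=O)CCc1c(OC)cc(C)cc1OC
F3 | step 5 | methyl 4,8-dimethoxy-6-methyl-1-oxo-2,3-dihydroazulene-8a(1H)-carboxylate (C8a arranged as in 13) | COC1=CC(C)=CC(OC)=C2CCC(=O)[C@]12C(=O)OC
F4 | step 5 | 8a-(hydroxymethyl)-4,8-dimethoxy-6-methyl-1,2,3,8a-tetrahydroazulen-1-ol (either carbinol epimer) | COC1=CC(C)=CC(OC)=C2CCC(O)[C@]12CO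
F5 | step 5 | [1-hydroxy-4,8-dimethoxy-6-methyl-2,3-dihydroazulen-8a(1H)-yl]methyl 4-methylbenzenesulfonate | COC1=CC(C)=CC(OC)=C2CCC(O)[C@]12COS(=O)(=O)c3ccc(C)cc3
F6 | step 5 | 4,8-dimethoxy-6,8a-dimethyl-1,2,3,8a-tetrahydroazulen-1-ol (either carbinol epimer) | COC1=CC(C)=CC(OC)=C2CCC(O)[C@]12C
F7 | step 7 | 6-[2-(trimethylsilyl)ethoxy]-11,12,13-trinordauca-6,8-diene-2,10-dione (5αH) | O=C1C=C(C)C=C(OCC[Si](C)(C)C)[C@@H]2[C@]1(C)C(=O)CC2
F8 | step 7 | 10β-hydroxy-6-[2-(trimethylsilyl)ethoxy]-11,12,13-trinordauca-6,8-dien-2-one (5αH) | O[C@H]1C=C(C)C=C(OCC[Si](C)(C)C)[C@@H]2[C@]1(C)C(=O)CC2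
F9 | step 21 | 4β-hydroxy-6α-(4-methoxybenzoyloxy)dauc-8-en-10-one (5αH) | O=C1C=C(C)C[C@H](OC(=O)c3ccc(OC)cc3)[C@@H]2[C@]1(C)CC[C@@]2(O)C(C)C
F10 | step 21 | 6α-(4-methoxybenzoyloxy)dauc-8-ene-4β,10α-diol (5αH) | O[C@@H]1C=C(C)C[C@H](OC(=O)c3ccc(OC)cc3)[C@@H]2[C@]1(C)CC[C@@]2(O)C(C)C
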